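Z forms slowly from E and Q, with D as initiator and Q going in by portions, and the two earlier runs show how slowly.

the same everywhere: D 1.1 mM

| run | E | Q | remark | time |
|---|---|---|---|---|
| theta | 0.054 M | 0.12 M (in portions, 3) | run made earlier; portions every 4.0 min |  |
| gamma | 0.17 M | 0.12 M (in portions, 3) | run made earlier; portions every 4.0 min |  |
| autumn | 0.040 M | 0.120 M (in portions, 3) | the portions of Q follow each other after 4.0 min, the first at the start | 20 min |
| noon | 0.060 M | 0.120 M (in portions, 3) | the portions of Q follow each other after 4.0 min, the first at the start | 20 min |
| dawn | 0.10 M | 0.120 M (in portions, 3) | the portions of Q follow each other after 4.0 min, the first at the start | 20 min |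
| summer | 0.15 M | 0.120 M (in portions, 3) | the portions of Q follow each other after 4.0 min, the first at the start | 20 min |

| run | time / min | Z / % | E / % |
|---|---|---|---|
| theta | 1.33 | 1 | 96 |
| theta | 4.00 | 8 | 93 |
| theta | 6.00 | 13 | 85 |
| theta | 10.0 | 30 | 73 |
| theta | 15.0 | 49 | 51 |
| gamma | 1.33 | 0 | 98 |
| gamma | 4.00 | 2 | 98 |
| gamma | 6.00 | 5 | 97 |
| gamma | 10.0 | 9 | 90 |
| gamma | 15.0 | 16 | 85 |

(each reading ± 1.5 percentage points)

1. [Z] at the end for autumn, noon, dawn, summer, in this order
2. the course of these numbers from the first flask to the last (hardly changes / falls all the way / rises all the way / falls, then rises / rises, then falls)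

- "hardly changes" means that all values lie within two and a half points (for a concentration: within two and a half percent of the largest)

Does the charge of E matter? After 15.0 min, theta had turned 49% of its E into Z and gamma 16%. Those fractions stand 3.06 to one, while the charges stand 3.15 to one the other way. So, within the scatter, a fraction times its charge is the same in both runs, which reads as zero order in E over these two runs. Take that as the zero of the scale.

What does this ask of each flask? The readings give 0.0268 M of Z at 15.0 min, and the last interval adds 0.00222 M/min. My reach at 20 min is therefore 0.0379 M. Divided by a flask's charge of E, it gives that flask's claim, the fraction of its E that must turn into Z to keep pace. The claims are 94.8% for autumn, 63.2% for noon, 37.9% for dawn and 25.3% for summer.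

Can each flask pay? Theta's Z still stood level with gamma's at 15.0 min, with a reading of 0.0275 M of E in theta at that time. That amount is 68.8% of autumn's charge and 45.9% of noon's, yet their claims would leave 5.20% and 36.8%. Dawn would keep 62.1% against 27.5%, and summer 74.7% against 18.4%. So I put dawn and summer at the reach, level with each other, and noon and autumn below it, autumn lower; of the courses on offer, rises all the way is the nearest to that row, and it is the one I commit to.

The forecast gave 0.035 M, 0.037 M, 0.037 M, 0.037 M, and hardly changes, its last three values standing below my reach: “This should apply to every flask, since E is not limiting.”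

The simulation gives 0.0333 M, 0.0367 M, 0.0374 M, 0.0376 M, which rises all the way, with the first flask 11.4% below the last.

    D → 2 L (k = 8.39 × 10⁻⁵ /s)
    E + L → G (k = 83000 /M/s)
    Q + G → Z + L (k = 26800 /M/s)
    2 G → J (k = 4.00 × 10⁸ /M/s)
    2 L → X (k = 4.00 × 10⁷ /M/s)

Autumn ended with 16.4% of its E still there, and its Z stood at 83.2% against a claim of 94.8%. Summer's claim was 25.3%, and its Z stood at 25.0%.

The readings come from a simulation with made-up constants, noise included.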